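**Retrosynthetic overview**
1. C14 is carried as CH2O–Si and oxidised last (CH2OH → CHO → CO2H); the two angelates are put on the C8/C9 diol released from an L-tartrate acetonide.
2. Ten-membered ring (second ring): C1–C10 bond by intramolecular Nozaki–Hiyama–Kishi coupling, then 1,3-transposition of the allylic alcohol to give C1=C10 and C14–OH.
3. Key union and first ring: C6–C7 bond by intermolecular carbonyl allylation of (Z)-enal 7 with the 2-(methoxycarbonyl)allylboronate 16; the adduct closes to the trans α-methylene-γ-butyrolactone.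
4. 16 comes from dimethyl 2,3-O-isopropylidene-L-tartrate (C7–C10, supplies C8 and C9); 7 comes from pent-4-yn-1-ol (Z C4=C5 by cuprate addition to an ynoate).
5. Ring order: γ-lactone (step 11), then the carbocycle (step 14).

Assumption: germacrane numbering is used for atom labels (C6 lactone O–CH, C7 ring-fusion CH, C8/C9 acyloxy CH, C10/C14 the C(=)–CO2H unit, C11–C13 the methylene-lactone carbons, C15 the methyl); the SMILES is read as 6R,7S,8S,9S with both ring olefins ring-cis.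

**Route**

Step 1
Reactants: 1 pent-4-yn-1-ol
Product: 2 tert-butyl(dimethyl)(pent-4-yn-1-yloxy)silane
Conditions: TBSCl, imidazole, DMF, 0 °C → rt
Reagents that add atoms: tert-butyldimethylsilyl chloride, CC(C)(C)[Si](C)(C)Cl
Why: Routine silyl ether formation protects the future C1 oxygen through the organometallic steps.

Step 2
Reactants: 2 tert-butyl(dimethyl)(pent-4-yn-1-yloxy)silane
Product: 4 methyl 6-{[tert-butyl(dimethyl)silyl]oxy}hex-2-ynoate, via lithium acetylide 3 (not isolated)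
Conditions: n-BuLi, THF, −78 °C; then ClCO2Me, −78 → 0 °C
Reagents that add atoms: n-butyllithium, [Li]CCCC (lithium of 3); methyl chloroformate, COC(=O)Cl
Why: C-acylation of the lithium acetylide with the chloroformate installs C6 as an ester and gives the ynoate needed for a stereodefined trisubstituted olefin.

Step 3
Reactants: 4 methyl 6-{[tert-butyl(dimethyl)silyl]oxy}hex-2-ynoate
Product: 5 methyl (2Z)-6-{[tert-butyl(dimethyl)silyl]oxy}-3-methylhex-2-enoate
Conditions: Me2CuLi (from CuBr·SMe2 and 2 MeLi), THF, −78 °C; MeOH, −78 °C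
Reagents that add atoms: lithium dimethylcuprate, [Li+].C[Cu-]C
Why: syn-Carbocupration of the ynoate (organocuprate conjugate addition) and protonation at −78 °C with retention leave the chain cis to the ester, which is the Z geometry of C4=C5.

Step 4
Reactants: 5 methyl (2Z)-6-{[tert-butyl(dimethyl)silyl]oxy}-3-methylhex-2-enoate
Product: 6 (2Z)-6-{[tert-butyl(dimethyl)silyl]oxy}-3-methylhex-2-en-1-ol
Conditions: i-Bu2AlH (2.5 equiv), CH2Cl2, −78 °C
Reagents that add atoms: none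
Why: 1,2-Reduction of the enoate by the aluminium hydride gives the neryl-type allylic alcohol without touching the olefin geometry.

Step 5
Reactants: 6 (2Z)-6-{[tert-butyl(dimethyl)silyl]oxy}-3-methylhex-2-en-1-ol
Product: 7 (2Z)-6-{[tert-butyl(dimethyl)silyl]oxy}-3-methylhex-2-enal
Conditions: MnO2, CH2Cl2, 0 °C → rt
Reagents that add atoms: none
Why: Neutral allylic oxidation with MnO2 gives the Z-enal with minimal Z/E isomerisation (as for nerol to neral), and 7 is used at once.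

Step 6
Reactants: 8 dimethyl (4R,5R)-2,2-dimethyl-1,3-dioxolane-4,5-dicarboxylate (dimethyl 2,3-O-isopropylidene-L-tartrate)
Product: 10 (4S,5S)-4,5-diethynyl-2,2-dimethyl-1,3-dioxolane, via dialdehyde 9 (not isolated)
Conditions: i-Bu2AlH (2.1 equiv), CH2Cl2, −78 °C; then MeOH, K2CO3, MeCOC(N2)P(O)(OMe)2, −78 °C → rt
Reagents that add atoms: dimethyl (1-diazo-2-oxopropyl)phosphonate, CC(=O)C(=[N+]=[N-])P(=O)(OC)OC
Why: Half-reduction of both α-alkoxy esters to the aldehyde stage and in-flask Seyferth–Gilbert homologation (Ohira–Bestmann reagent) give the C2-symmetric diyne, with C8 and C9 taken unchanged from L-tartrate and the trans-dioxolane being the favoured arrangement should the dialdehyde epimerise.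

Step 7
Reactants: 10 (4S,5S)-4,5-diethynyl-2,2-dimethyl-1,3-dioxolane
Product: 11 (4S,5R)-4-ethynyl-2,2-dimethyl-5-[1-(tributylstannyl)ethenyl]-1,3-dioxolane
Conditions: Bu3SnH (1.0 equiv), Mo(CO)3(CNtBu)3 (3 mol %), hydroquinone, THF, 55 °C; recovered 10 recycled
Reagents that add atoms: tributyltin hydride, CCCC[SnH](CCCC)CCCC
Why: Molybdenum-catalysed hydrostannation places tin on the internal carbon next to the propargylic oxygen (Markovnikov, syn addition), and because 10 is C2-symmetric a single mono-adduct results from one equivalent of stannane.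

Step 8
Reactants: 11 (4S,5R)-4-ethynyl-2,2-dimethyl-5-[1-(tributylstannyl)ethenyl]-1,3-dioxolane
Product: 13 methyl 3-{(4S,5R)-2,2-dimethyl-5-[1-(tributylstannyl)ethenyl]-1,3-dioxolan-4-yl}prop-2-ynoate, via lithium acetylide 12 (not isolated)
Conditions: LiN(i-Pr)2 (1.0 equiv), THF, −78 °C; then ClCO2Me, −78 → 0 °C
Reagents that add atoms: lithium diisopropylamide, CC(C)[N-]C(C)C.[Li+] (lithium of 12); methyl chloroformate, COC(=O)Cl
Why: The remaining terminal alkyne is deprotonated by the amide base without tin–lithium exchange and C-acylated to the ynoate that becomes C7, C11 and C12.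

Step 9
Reactants: 13 methyl 3-{(4S,5R)-2,2-dimethyl-5-[1-(tributylstannyl)ethenyl]-1,3-dioxolan-4-yl}prop-2-ynoate
Product: 14 methyl 3-[(4S,5R)-5-(1-iodoethenyl)-2,2-dimethyl-1,3-dioxolan-4-yl]prop-2-ynoate
Conditions: N-iodosuccinimide, CH2Cl2, 0 °C
Reagents that add atoms: N-iodosuccinimide, O=C1CCC(=O)N1I
Why: ipso-Iododestannylation converts the alkenylstannane into the 2-iodoalkene needed for the later Nozaki–Hiyama–Kishi step, while the electron-poor ynoate is inert to the iodinating agent.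

Step 10
Reactants: 14 methyl 3-[(4S,5R)-5-(1-iodoethenyl)-2,2-dimethyl-1,3-dioxolan-4-yl]prop-2-ynoate
Product: 16 methyl (2Z)-3-[(4S,5R)-5-(1-iodoethenyl)-2,2-dimethyl-1,3-dioxolan-4-yl]-2-[(4,4,5,5-tetramethyl-1,3,2-dioxaborolan-2-yl)methyl]prop-2-enoate, via alkenylalane 15 (not isolated)
Conditions: i-Bu2AlH, HMPA, THF, 0 °C; then ICH2Bpin, 0 °C → rt
Reagents that add atoms: diisobutylaluminium hydride, CC(C)C[AlH]CC(C)C (aluminium of 15); 2-(iodomethyl)-4,4,5,5-tetramethyl-1,3,2-dioxaborolane, ICB1OC(C)(C)C(C)(C)O1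
Why: Conjugate syn-hydroalumination of the ynoate puts H on C7 and Al on C11 cis to each other, and the alkenylalane is homologated with retention by the iodomethylboronate (boron ate complex, 1,2-shift) so that C8 ends trans to CH2B, the E-crotyl-type geometry.

Step 11
Reactants: 7 (2Z)-6-{[tert-butyl(dimethyl)silyl]oxy}-3-methylhex-2-enal; 16 methyl (2Z)-3-[(4S,5R)-5-(1-iodoethenyl)-2,2-dimethyl-1,3-dioxolan-4-yl]-2-[(4,4,5,5-tetramethyl-1,3,2-dioxaborolan-2-yl)methyl]prop-2-enoate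
Product: 18 (4S,5R)-5-[(1Z)-5-{[tert-butyl(dimethyl)silyl]oxy}-2-methylpent-1-en-1-yl]-4-[(4S,5R)-5-(1-iodoethenyl)-2,2-dimethyl-1,3-dioxolan-4-yl]-3-methylideneoxolan-2-one, via pinacol borate 17 (not isolated)
Conditions: Sc(OTf)3 (10 mol %), toluene, −40 °C → rt; then TsOH·H2O (10 mol %), rt
Reagents that add atoms: none
Why: Carbonyl allylation (Lewis-acid-accelerated allylboration with a 2-alkoxycarbonyl allylboronate) through a closed chair transition state: C8, trans to CH2B, sits equatorial and gives the 6,7-anti adduct, the C8–H bond eclipses C7=C11 to avoid A(1,3) strain with the ester so the aldehyde adds to the face away from C9 (sets 7S and 6R), and the anti borate closes to the trans-lactone.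

Step 12
Reactants: 18 (the silyl ether lactone above)
Product: 19 (4S,5R)-5-[(1Z)-5-hydroxy-2-methylpent-1-en-1-yl]-4-[(4S,5R)-5-(1-iodoethenyl)-2,2-dimethyl-1,3-dioxolan-4-yl]-3-methylideneoxolan-2-one
Conditions: HF·pyridine, pyridine, THF, 0 °C → rt
Reagents that add atoms: none
Why: Buffered fluoride cleaves the primary silyl ether selectively and leaves the acetonide, the iodoalkene and the methylene lactone untouched.

Step 13
Reactants: 19 (the primary alcohol above)
Product: 20 (4Z)-5-{(2R,3S)-3-[(4S,5R)-5-(1-iodoethenyl)-2,2-dimethyl-1,3-dioxolan-4-yl]-4-methylidene-5-oxooxolan-2-yl}-4-methylpent-4-enal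
Conditions: Dess–Martin periodinane, NaHCO3, CH2Cl2, 0 °C → rt
Reagents that add atoms: none
Why: Buffered Dess–Martin oxidation gives the C1 aldehyde without epimerisation or conjugate addition to the methylene lactone.

Step 14
Reactants: 20 (the iodoalkene aldehyde above)
Product: 21 (1RS,4Z,6R,7S,8S,9S)-1-hydroxy-8,9-(isopropylidenedioxy)germacra-4,10(14),11(13)-trien-12,6-olide
Conditions: CrCl2 (8 equiv), NiCl2 (2 mol %), DMSO/THF, rt, 0.003 M, slow addition
Reagents that add atoms: none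
Why: Nozaki–Hiyama–Kishi reaction: NiCl2-catalysed conversion of the 2-iodoalkene into an alkenylchromium species of trivalent chromium that adds only to the aldehyde, high dilution favours the ten-membered ring, and the C1 configuration is irrelevant because C1 becomes sp2 in step 15.

Step 15
Reactants: 21 (the C1 carbinol mixture above)
Product: 22 (1(10)Z,4Z,6R,7S,8S,9S)-14-hydroxy-8,9-(isopropylidenedioxy)germacra-1(10),4,11(13)-trien-12,6-olide
Conditions: Ph3SiOReO3 (5 mol %), Et2O, 0 °C → rt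
Reagents that add atoms: none
Why: Rhenium-oxo-catalysed 1,3-transposition of the allylic alcohol ([3,3] shift of the allyl perrhenate) is reversible and drains to the primary alcohol with the trisubstituted endocyclic olefin, and the ten-membered ring with its second cis olefin strongly favours the ring-cis C1=C10 geometry (C2 cis to C9) of the target.

Step 16
Reactants: 22 (the primary allylic alcohol above)
Product: 23 (1(10)Z,4Z,6R,7S,8S,9S)-14-[(tert-butyldiphenylsilyl)oxy]-8,9-(isopropylidenedioxy)germacra-1(10),4,11(13)-trien-12,6-olide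
Conditions: TBDPSCl, imidazole, CH2Cl2, 0 °C → rt
Reagents that add atoms: tert-butyldiphenylsilyl chloride, CC(C)(C)[Si](Cl)(c1ccccc1)c1ccccc1
Why: Silylation with an acid-stable group keeps C14 at the alcohol level so that it can neither lactonise onto O8 nor be acylated in the next two steps.

Step 17
Reactants: 23 (the silyl ether acetonide above)
Product: 24 (1(10)Z,4Z,6R,7R,8S,9S)-14-[(tert-butyldiphenylsilyl)oxy]-8,9-dihydroxygermacra-1(10),4,11(13)-trien-12,6-olide (7R only through a change in CIP ranking; no centre is inverted)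
Conditions: AcOH/H2O 4:1, 45 °C
Reagents that add atoms: none
Why: Mild aqueous acid hydrolyses the acetonide to the C8/C9 diol while the silyl ether and lactone survive, and the cis,cis-diene is not prone to transannular cyclisation under these conditions.

Step 18
Reactants: 24 (the diol above); 25 angelic acid ((2Z)-2-methylbut-2-enoic acid)
Product: 27 (1(10)Z,4Z,6R,7S,8S,9S)-8,9-bis{[(2Z)-2-methylbut-2-enoyl]oxy}-14-[(tert-butyldiphenylsilyl)oxy]germacra-1(10),4,11(13)-trien-12,6-olide, via mixed anhydride 26 (not isolated)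
Conditions: 25, 2,4,6-Cl3C6H2COCl, Et3N, toluene, rt, 2 h; then 24, 75 °C
Reagents that add atoms: 2,4,6-trichlorobenzoyl chloride, O=C(Cl)c1c(Cl)cc(Cl)cc1Cl (aroyl group of 26 only)
Why: Yamaguchi-type esterification with the preformed mixed anhydride and no DMAP acylates both secondary hydroxyls without the angelate-to-tiglate isomerisation that nucleophilic catalysts cause.

Step 19
Reactants: 27 (the bis-angelate silyl ether above)
Product: 28 (1(10)Z,4Z,6R,7S,8S,9S)-8,9-bis{[(2Z)-2-methylbut-2-enoyl]oxy}-14-hydroxygermacra-1(10),4,11(13)-trien-12,6-olide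
Conditions: HF·pyridine, pyridine, THF, 0 °C → rt
Reagents that add atoms: none
Why: Buffered HF·pyridine removes the silyl ether without ester migration or hydrolysis.

Step 20
Reactants: 28 (the primary allylic alcohol above)
Product: 29 (1(10)E,4Z,6R,7S,8S,9S)-8,9-bis{[(2Z)-2-methylbut-2-enoyl]oxy}-14-oxogermacra-1(10),4,11(13)-trien-12,6-olide (descriptor changes from Z to E by CIP ranking only)
Conditions: MnO2, CH2Cl2, rt
Reagents that add atoms: none
Why: MnO2 oxidises only the primary allylic alcohol to the enal.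

Step 21
Reactants: 29 (the enal above)
Product: 30 (1(10)E,4Z,6R,7S,8S,9S)-8,9-bis{[(2Z)-2-methylbut-2-enoyl]oxy}-12,6-olidogermacra-1(10),4,11(13)-trien-14-oic acid (CNP0154468.1)
Conditions: NaClO2, NaH2PO4, 2-methylbut-2-ene, t-BuOH/H2O, 0 °C → rt
Reagents that add atoms: sodium chlorite, [Na+].[O-]Cl=O
Why: Pinnick oxidation with a hypochlorite scavenger converts the enal into the acid without touching the olefins, the angelates or the lactone.

**Compound list**

1 | pent-4-yn-1-ol | OCCCC#C | starting material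
2 | tert-butyl(dimethyl)(pent-4-yn-1-yloxy)silane | C#CCCCO[Si](C)(C)C(C)(C)C | intermediate
3 | (5-{[tert-butyl(dimethyl)silyl]oxy}pent-1-yn-1-yl)lithium | [Li]C#CCCCO[Si](C)(C)C(C)(C)C | intermediate (not isolated)
4 | methyl 6-{[tert-butyl(dimethyl)silyl]oxy}hex-2-ynoate | COC(=O)C#CCCCO[Si](C)(C)C(C)(C)C | intermediate
5 | methyl (2Z)-6-{[tert-butyl(dimethyl)silyl]oxy}-3-methylhex-2-enoate | COC(=O)/C=C(/C)CCCO[Si](C)(C)C(C)(C)C | intermediate
6 | (2Z)-6-{[tert-butyl(dimethyl)silyl]oxy}-3-methylhex-2-en-1-ol | OC/C=C(/C)CCCO[Si](C)(C)C(C)(C)C | intermediate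
7 | (2Z)-6-{[tert-butyl(dimethyl)silyl]oxy}-3-methylhex-2-enal | O=C/C=C(/C)CCCO[Si](C)(C)C(C)(C)C | intermediate
8 | dimethyl (4R,5R)-2,2-dimethyl-1,3-dioxolane-4,5-dicarboxylate | COC(=O)[C@@H]1OC(C)(C)O[C@H]1C(=O)OC | starting material
9 | (4R,5R)-2,2-dimethyl-1,3-dioxolane-4,5-dicarbaldehyde | O=C[C@@H]1OC(C)(C)O[C@H]1C=O | intermediate (not isolated)
10 | (4S,5S)-4,5-diethynyl-2,2-dimethyl-1,3-dioxolane | C#C[C@@H]1OC(C)(C)O[C@H]1C#C | intermediate
11 | (4S,5R)-4-ethynyl-2,2-dimethyl-5-[1-(tributylstannyl)ethenyl]-1,3-dioxolane | C#C[C@@H]1OC(C)(C)O[C@H]1C(=C)[Sn](CCCC)(CCCC)CCCC | intermediate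
12 | lithium acetylide of 11 | [Li]C#C[C@@H]1OC(C)(C)O[C@H]1C(=C)[Sn](CCCC)(CCCC)CCCC | intermediate (not isolated)
13 | methyl 3-{(4S,5R)-2,2-dimethyl-5-[1-(tributylstannyl)ethenyl]-1,3-dioxolan-4-yl}prop-2-ynoate | COC(=O)C#C[C@@H]1OC(C)(C)O[C@H]1C(=C)[Sn](CCCC)(CCCC)CCCC | intermediate
14 | methyl 3-[(4S,5R)-5-(1-iodoethenyl)-2,2-dimethyl-1,3-dioxolan-4-yl]prop-2-ynoate | COC(=O)C#C[C@@H]1OC(C)(C)O[C@H]1C(I)=C | intermediate
15 | methyl (2E)-2-[bis(2-methylpropyl)alumanyl]-3-[(4S,5R)-5-(1-iodoethenyl)-2,2-dimethyl-1,3-dioxolan-4-yl]prop-2-enoate (H and Al cis) | COC(=O)/C([Al](CC(C)C)CC(C)C)=C\[C@@H]1OC(C)(C)O[C@H]1C(I)=C | intermediate (not isolated)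
16 | methyl (2Z)-3-[(4S,5R)-5-(1-iodoethenyl)-2,2-dimethyl-1,3-dioxolan-4-yl]-2-[(4,4,5,5-tetramethyl-1,3,2-dioxaborolan-2-yl)methyl]prop-2-enoate | COC(=O)/C(CB1OC(C)(C)C(C)(C)O1)=C\[C@@H]2OC(C)(C)O[C@H]2C(I)=C | intermediate
17 | methyl (3S,4R,5Z)-9-{[tert-butyl(dimethyl)silyl]oxy}-3-[(4S,5R)-5-(1-iodoethenyl)-2,2-dimethyl-1,3-dioxolan-4-yl]-6-methyl-2-methylidene-4-[(4,4,5,5-tetramethyl-1,3,2-dioxaborolan-2-yl)oxy]non-5-enoate | C=C(C(=O)OC)[C@@H]([C@H](OB1OC(C)(C)C(C)(C)O1)/C=C(/C)CCCO[Si](C)(C)C(C)(C)C)[C@@H]2OC(C)(C)O[C@H]2C(I)=C | intermediate (not isolated)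
18 | (4S,5R)-5-[(1Z)-5-{[tert-butyl(dimethyl)silyl]oxy}-2-methylpent-1-en-1-yl]-4-[(4S,5R)-5-(1-iodoethenyl)-2,2-dimethyl-1,3-dioxolan-4-yl]-3-methylideneoxolan-2-one | C=C1C(=O)O[C@H](/C=C(/C)CCCO[Si](C)(C)C(C)(C)C)[C@H]1[C@@H]2OC(C)(C)O[C@H]2C(I)=C | intermediate
19 | (4S,5R)-5-[(1Z)-5-hydroxy-2-methylpent-1-en-1-yl]-4-[(4S,5R)-5-(1-iodoethenyl)-2,2-dimethyl-1,3-dioxolan-4-yl]-3-methylideneoxolan-2-one | C=C1C(=O)O[C@H](/C=C(/C)CCCO)[C@H]1[C@@H]2OC(C)(C)O[C@H]2C(I)=C | intermediate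
20 | (4Z)-5-{(2R,3S)-3-[(4S,5R)-5-(1-iodoethenyl)-2,2-dimethyl-1,3-dioxolan-4-yl]-4-methylidene-5-oxooxolan-2-yl}-4-methylpent-4-enal | C=C1C(=O)O[C@H](/C=C(/C)CCC=O)[C@H]1[C@@H]2OC(C)(C)O[C@H]2C(I)=C | intermediate
21 | (1RS,4Z,6R,7S,8S,9S)-1-hydroxy-8,9-(isopropylidenedioxy)germacra-4,10(14),11(13)-trien-12,6-olide (both C1 epimers) | C=C1C(=O)O[C@@H]2/C=C(/C)CCC(O)C(=C)[C@@H]3OC(C)(C)O[C@H]3[C@@H]12 | intermediate
22 | (1(10)Z,4Z,6R,7S,8S,9S)-14-hydroxy-8,9-(isopropylidenedioxy)germacra-1(10),4,11(13)-trien-12,6-olide | C=C1C(=O)O[C@@H]2/C=C(/C)CC/C=C(/CO)[C@@H]3OC(C)(C)O[C@H]3[C@@H]12 | intermediate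
23 | (1(10)Z,4Z,6R,7S,8S,9S)-14-[(tert-butyldiphenylsilyl)oxy]-8,9-(isopropylidenedioxy)germacra-1(10),4,11(13)-trien-12,6-olide | C=C1C(=O)O[C@@H]2/C=C(/C)CC/C=C(/CO[Si](c4ccccc4)(c4ccccc4)C(C)(C)C)[C@@H]3OC(C)(C)O[C@H]3[C@@H]12 | intermediate
24 | (1(10)Z,4Z,6R,7R,8S,9S)-14-[(tert-butyldiphenylsilyl)oxy]-8,9-dihydroxygermacra-1(10),4,11(13)-trien-12,6-olide | C=C1C(=O)O[C@@H]2/C=C(/C)CC/C=C(/CO[Si](c3ccccc3)(c3ccccc3)C(C)(C)C)[C@H](O)[C@@H](O)[C@@H]12 | intermediate
25 | angelic acid, (2Z)-2-methylbut-2-enoic acid | C/C=C(/C)C(=O)O | starting material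
26 | (2Z)-2-methylbut-2-enoic 2,4,6-trichlorobenzoic anhydride | C/C=C(/C)C(=O)OC(=O)c1c(Cl)cc(Cl)cc1Cl | intermediate (not isolated)
27 | (1(10)Z,4Z,6R,7S,8S,9S)-8,9-bis{[(2Z)-2-methylbut-2-enoyl]oxy}-14-[(tert-butyldiphenylsilyl)oxy]germacra-1(10),4,11(13)-trien-12,6-olide | C=C1C(=O)O[C@@H]2/C=C(/C)CC/C=C(/CO[Si](c3ccccc3)(c3ccccc3)C(C)(C)C)[C@H](OC(=O)/C(C)=C\C)[C@@H](OC(=O)/C(C)=C\C)[C@@H]12 | intermediate
28 | (1(10)Z,4Z,6R,7S,8S,9S)-8,9-bis{[(2Z)-2-methylbut-2-enoyl]oxy}-14-hydroxygermacra-1(10),4,11(13)-trien-12,6-olide | C=C1C(=O)O[C@@H]2/C=C(/C)CC/C=C(/CO)[C@H](OC(=O)/C(C)=C\C)[C@@H](OC(=O)/C(C)=C\C)[C@@H]12 | intermediate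
29 | (1(10)E,4Z,6R,7S,8S,9S)-8,9-bis{[(2Z)-2-methylbut-2-enoyl]oxy}-14-oxogermacra-1(10),4,11(13)-trien-12,6-olide | C=C1C(=O)O[C@@H]2/C=C(/C)CC/C=C(/C=O)[C@H](OC(=O)/C(C)=C\C)[C@@H](OC(=O)/C(C)=C\C)[C@@H]12 | intermediate
30 | (1(10)E,4Z,6R,7S,8S,9S)-8,9-bis{[(2Z)-2-methylbut-2-enoyl]oxy}-12,6-olidogermacra-1(10),4,11(13)-trien-14-oic acid (CNP0154468.1) | C=C1C(=O)O[C@@H]2/C=C(/C)CC/C=C(/C(=O)O)[C@H](OC(=O)/C(C)=C\C)[C@@H](OC(=O)/C(C)=C\C)[C@@H]12 | target

**Step count**

Total: 21 steps. Longest linear sequence: 16 steps (steps 6–21 from 8, or equally steps 1–5 and 11–21 from 1).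

**Three steps most likely to fail, with fallbacks**

Step 11 (allylboration and lactonisation). The β,β-disubstituted Z-enal is a weak electrophile that can isomerise, and the facial selectivity rests on the A(1,3)-strain model rather than on a direct precedent. The fallback sets out from 14 and comes back at 18. The alkenylalane 15 is trapped with paraformaldehyde instead of the boronate to give the allylic alcohol F1, which CBr4/PPh3 converts into the allylic bromide F2. Indium powder in THF/H2O with enal 7 then gives a Barbier allylation; this is expected to be syn-selective for such 2-(bromomethyl)alk-2-enoates and to use the same face of C7, so it should deliver the 6-epi hydroxy ester F3. LiOH hydrolysis gives the hydroxy acid F4, and Mitsunobu lactonisation (PPh3, DIAD, THF, 0 °C) closes the ring with inversion at C6 to give 18.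

Step 14 (ten-membered ring by Nozaki–Hiyama–Kishi coupling). Ring strain and the two fused five-membered rings may favour oligomers or simple reduction of the iodide. The fallback sets out from 20 and comes back at 23, bypassing steps 14–16. Wittig methylenation of the aldehyde (Ph3P=CH2, THF, −78 °C) gives the terminal alkene F5. Stille coupling of its iodoalkene with Bu3SnCH2OH (Pd(PPh3)4, dioxane, 90 °C) gives the 2-substituted allylic alcohol F6, and TBDPSCl/imidazole gives the silyl ether F7. Ring-closing metathesis of the two terminal olefins (second-generation Grubbs catalyst RuCl2(=CHPh)(PCy3)(H2IMes), toluene, 80 °C, high dilution) is expected to give the ring-cis trisubstituted olefin and so leads directly to 23.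

Step 15 (1,3-transposition). The equilibrium may stop short, or the Lewis-acidic rhenium catalyst may ionise the allylic system. The fallback sets out from 21 and comes back at 22. SOCl2 in Et2O at 0 °C converts the secondary allylic alcohol with allylic shift (SNi′) into the rearranged primary allylic chloride F8. AgOCOCF3 in CH2Cl2 exchanges chloride for the trifluoroacetate F9 at the less hindered primary terminus, and F9 is cleaved by aqueous NaHCO3 during work-up to give 22.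

**Further compounds**

F1 | step 11 | methyl (2Z)-2-(hydroxymethyl)-3-[(4S,5R)-5-(1-iodoethenyl)-2,2-dimethyl-1,3-dioxolan-4-yl]prop-2-enoate | COC(=O)/C(CO)=C\[C@@H]1OC(C)(C)O[C@H]1C(I)=C
F2 | step 11 | methyl (2E)-2-(bromomethyl)-3-[(4S,5R)-5-(1-iodoethenyl)-2,2-dimethyl-1,3-dioxolan-4-yl]prop-2-enoate | COC(=O)/C(CBr)=C\[C@@H]1OC(C)(C)O[C@H]1C(I)=C
F3 | step 11 | methyl (3S,4S,5Z)-9-{[tert-butyl(dimethyl)silyl]oxy}-4-hydroxy-3-[(4S,5R)-5-(1-iodoethenyl)-2,2-dimethyl-1,3-dioxolan-4-yl]-6-methyl-2-methylidenenon-5-enoate | C=C(C(=O)OC)[C@@H]([C@@H](O)/C=C(/C)CCCO[Si](C)(C)C(C)(C)C)[C@@H]1OC(C)(C)O[C@H]1C(I)=C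
F4 | step 11 | (3S,4S,5Z)-9-{[tert-butyl(dimethyl)silyl]oxy}-4-hydroxy-3-[(4S,5R)-5-(1-iodoethenyl)-2,2-dimethyl-1,3-dioxolan-4-yl]-6-methyl-2-methylidenenon-5-enoic acid | C=C(C(=O)O)[C@@H]([C@@H](O)/C=C(/C)CCCO[Si](C)(C)C(C)(C)C)[C@@H]1OC(C)(C)O[C@H]1C(I)=C
F5 | step 14 | (4S,5R)-4-[(4S,5R)-5-(1-iodoethenyl)-2,2-dimethyl-1,3-dioxolan-4-yl]-3-methylidene-5-[(1Z)-2-methylhexa-1,5-dien-1-yl]oxolan-2-one | C=C1C(=O)O[C@H](/C=C(/C)CCC=C)[C@H]1[C@@H]2OC(C)(C)O[C@H]2C(I)=C
F6 | step 14 | (4S,5R)-4-[(4S,5S)-5-(3-hydroxyprop-1-en-2-yl)-2,2-dimethyl-1,3-dioxolan-4-yl]-3-methylidene-5-[(1Z)-2-methylhexa-1,5-dien-1-yl]oxolan-2-one | C=C1C(=O)O[C@H](/C=C(/C)CCC=C)[C@H]1[C@@H]2OC(C)(C)O[C@H]2C(=C)CO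
F7 | step 14 | (4S,5R)-4-[(4S,5S)-5-{3-[(tert-butyldiphenylsilyl)oxy]prop-1-en-2-yl}-2,2-dimethyl-1,3-dioxolan-4-yl]-3-methylidene-5-[(1Z)-2-methylhexa-1,5-dien-1-yl]oxolan-2-one | C=C1C(=O)O[C@H](/C=C(/C)CCC=C)[C@H]1[C@@H]2OC(C)(C)O[C@H]2C(=C)CO[Si](c3ccccc3)(c3ccccc3)C(C)(C)C
F8 | step 15 | (1(10)E,4Z,6R,7S,8S,9S)-14-chloro-8,9-(isopropylidenedioxy)germacra-1(10),4,11(13)-trien-12,6-olide | C=C1C(=O)O[C@@H]2/C=C(/C)CC/C=C(/CCl)[C@@H]3OC(C)(C)O[C@H]3[C@@H]12
F9 | step 15 | (1(10)Z,4Z,6R,7S,8S,9S)-8,9-(isopropylidenedioxy)-14-(trifluoroacetoxy)germacra-1(10),4,11(13)-trien-12,6-olide | C=C1C(=O)O[C@@H]2/C=C(/C)CC/C=C(/COC(=O)C(F)(F)F)[C@@H]3OC(C)(C)O[C@H]3[C@@H]12
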